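The readings were generated by integration with made-up constants, noise included.

The pitfall in repeating this run is to read percent as speed. At 3.00 h the beta run stands at 11.1% and the theta run at 23.7%, yet these are percentages of different charges.

| setting | theta | beta | Friday's | Tuesday's |
|---|---|---|---|---|
| solid substrate | 0.028 M | 0.063 M | 0.042 M | 0.042 M |
| remark | run made earlier | run made earlier |  |  |
| time |  |  | 4.0 h | 12 h |

| run | time / h | target / % |
|---|---|---|
| theta | 0.667 | 4.9 |
| theta | 1.50 | 11.1 |
| theta | 3.00 | 23.7 |
| theta | 5.00 | 39.5 |
| beta | 0.667 | 2.0 |
| beta | 1.50 | 5.1 |
| beta | 3.00 | 11.1 |
| beta | 5.00 | 30.6 |

(each reading ± 0.5 percentage points)

- percentages count the solid substrate that a species holds: one side product counts as two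
- solid, in amounts per volume of the solution: solid substrate
- the analysis behind the earlier runs scatters by 0.5 percentage points, standard deviation
- steps under discussion: starting material + 2 target -> 3 target; starting material -> target; starting material + target -> side product; solid substrate <-> starting material
- at the start none of the solid substrate is in solution
- what has only dissolved of solid substrate counts as not reacted

- which one finishes higher in amount of target, in percent of the solid substrate charged ("neither" within 2 percentage points) (Friday's / Tuesday's / neither)
- amount of target at the end, in percent of the solid substrate charged, Friday's
- amount of target at the end, in percent of the solid substrate charged, Tuesday's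

Does the charge matter early on? I convert to concentration. At that time the beta run holds 0.00699 M of target and the theta run 0.00664 M, a ratio of 1.05 against a charge ratio of 2.25. So I read the early making of target as zero order in the charge: concentration follows the clock, and percent is that concentration over the charge.

How long does that hold at 0.042 M? By 5.00 h the theta run has 0.0111 M against 0.0193 M in the beta run. The two runs still nearly agree at 3.00 h, so I read the theta run's charge of 0.028 M as showing in the target only after about that time. Scaling by charge, a rough estimate, I expect Friday's to stay with the beta run until about 4.50 h, longer than Friday's 4.0 h. So I let Friday's follow the beta run up to its end. The beta run rises faster after 3.00 h than before it, so I take the geometric mean of the two beta readings around that time. This gives the clock concentration of target at 4.0 h, 0.0116 M, which is 27.6% of Friday's charge.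

Is Tuesday's clearly ahead? The beta concentration at 5.00 h over this charge is 45.9%, more than Friday's figure by over the margin. Tuesday's has the same charge as Friday's and runs past that reading, so I commit to Tuesday's, at about that figure or somewhat above.

The forecast also says Tuesday's, with 27.5% for Friday's but 82% for Tuesday's, far above mine, holding that by then “the fast autocatalysis has consumed all the substrate”.

The flask gives 25.7% for Friday's and 50.6% for Tuesday's, which ends with 49.4% as side product.

    starting material + 2 target → 3 target (k = 46.0 M⁻² min⁻¹)
    starting material → target (k = 0.00230 min⁻¹)
    starting material + target → side product (k = 0.270 M⁻¹ min⁻¹)
    solid substrate ⇌ starting material, rate k4*(cs4 - [starting material]) while solid is left; crystals form when [starting material] > cs4 (solubility = 20.0 mM, k = 0.110 min⁻¹)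

Friday's target is 0.0108 M, beside the clock concentration of 0.0116 M. A flask like Friday's with 0.071 M of solid substrate, read at the same time, should then show 16.3%, and it gives 15.2%.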